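## Structural features

The target is a flavanone: a benzene ring A fused to a dihydropyran-4-one ring C (a chroman-4-one), with ring B, a 4-methoxy-3-prenylphenyl group, attached through the single bond C2–C1'. Ring A carries hydroxyls at C5 and C7, the ring oxygen O1 at C8a and the ketone carbon C4 at C4a, so it is a 2,4,6-trioxygenated aryl ketone (an acylphloroglucinol). C2 is the only stereocentre and is (S); it is benzylic to the electron-rich ring B, bonded to O1 and β to the C4 carbonyl, and no second stereocentre stands next to it, so its configuration has to be set absolutely. The fragile points are four: the O1–C2 bond, which opens under base by retro-oxa-Michael (E1cB) reaction to the achiral chalcone and so racemizes C2; the para-methoxybenzylic C2–O bond, which ionizes under acid; the trisubstituted prenyl alkene (strong acid, hydrogenation, electrophiles); and the air-sensitive free phenols. The real difficulty is to place three oxygens and one acyl group on ring A without regiochemical ambiguity while C2 is made as a single enantiomer and is then never exposed to conditions that open or ionize it. The key step uses the alternation on ring A: the oxygens at C5, C7 and C8a alternate with C6, C8 and C4a exactly as the carbonyls C1 (ester), C3 and C5 of a linear poly-β-carbonyl ester alternate with its methylenes. The next carbonyl of the chain (C7) is the flavanone C4, the next methylene (C8) is C3 and the chain terminus (C9) is C2; the three ring oxygens therefore come from the ester carbonyl and the 3- and 5-ketones, not from the 7-ketone.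

## Logic of the disconnections

O1–C2 (ring C). The only stereocentre of 22 sits on this C–O bond, so it is cut first, which leads to 20. The gain is that ring C, with its base-labile O1–C2 bond, does not exist until the last step, and the stereochemical problem shrinks to that of a secondary benzylic carbinol. The forward step must be a stereospecific SN2 closure under neutral conditions; because it inverts, 20 must be (R). The two ortho hydroxyls of 20 are equivalent, so no regiochemical demand arises. The carbinol is carried as its silyl ether 19 until then.

C4a–C5 (ring A). In 19 the aromatic ring is cut between the acyl-bearing carbon and a neighbouring hydroxyl-bearing carbon, which unravels ring A into the linear chain of 17. The gain is that the positions of three oxygens and the acyl group are encoded in the order of carbonyls of an open chain. The forward step must close C6 onto the C1 ester and not C2 onto the C7 ketone, and must leave the C9 oxygen in place. Hence the methyl ester is matched to methoxide, magnesium is the counter-ion and C9–O is silylated.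

C6–C7 of the chain (the later C4–C4a bond). 17 is cut into the acyl donor 11, which holds ring B, the stereocentre and three chain carbons, and the six-carbon tricarbonyl unit 14, used as its trianion 15. The gain is convergence: the chiral half and the polyketide half are made separately. The forward step must acylate 15 at its terminal carbon only, and the acyl donor must resist enolization, β-elimination and over-addition. For that reason 11 is an N-methoxy-N-methylamide, not an acyl imidazolide or an ester.

14 back to 12. The 3,5-dioxohexanoate chain of 14 is already present in 12 as an enol lactone with one extra acetyl group. Forward, this needs lactone methanolysis and selective loss of that acetyl group, which Mg(OMe)2 in methanol does in one operation.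

C9–O stereocentre back to a carbonyl (11 from 10, 9 and 8). No skeletal bond is cut; amide, silyl ether and carbinol are traced back to the ketone of 8. The gain is that the stereocentre comes from a catalytic reduction of a β-keto ester, a well-behaved substrate class. The forward step must give the (R)-carbinol with high selectivity and must not touch the prenyl alkene, which points to transfer hydrogenation and away from H2.

C2–C3 (the ketone–CH2 bond of 8). This cut gives 5 and 6. The gain is a two-carbon extension from a simple benzoate. The forward step is a crossed Claisen condensation in which 5 can act only as acceptor; because 5 is an electron-rich ester, the enolate 7 is preformed.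

C3'–prenyl and O–CH3 (5 from 4, and 4 from 1 and 2). The aryl–allyl bond and the methyl ether are cut last. The forward demand is C-alkylation of the phenoxide 3 at the ortho carbon instead of at oxygen; the para position is blocked and the two ortho positions are equivalent.

## Other disconnections considered

Alternative 1: Ring C is cut at C3–C4 and O1–C2, so that it becomes the [4+2] adduct of an ortho-quinone methide and a styrene.
- Forward key step: a chiral BINOL-derived phosphoric acid would ionize the salicylaldehyde acetal A1 (2-(dimethoxymethyl)-3,5-bis(methoxymethoxy)phenol) with loss of methanol to the methoxy ortho-quinone methide A3. The styrene A2 (4-methoxy-3-prenylstyrene) would then add to this oxa-diene with inverse electron demand. Its CH2 terminus bonds to the former acetal carbon (C4) and the quinone methide oxygen to the benzylic carbon (C2), giving the chroman A4 ((2S,4S)-4-methoxy-5,7-bis(methoxymethoxy)-2-(4-methoxy-3-prenylphenyl)chroman).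
- In its favour: two bonds, ring C and the stereocentre C2 are made in one catalytic event from two achiral pieces of similar size, and C2 never carries a leaving group.
- Against it here: A4 is at the alcohol oxidation level at C4. The benzylic methyl ether must be oxidized to the ketone in a molecule that also holds a prenyl alkene, a second benzylic ether C–H at C2 and two electron-rich arenes. The prenyl double bond of A2 is a second nucleophilic alkene that can also engage A3. The acetal protecting groups and the C4 methoxy group sit in an acidic medium, and a final acidic deprotection is still needed.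
- Comparison on structure: this plan ignores the polyketide pattern of ring A and takes ring A preformed.
- Comparison on mechanism: face selection depends on an ion pair between A3 and the chiral phosphate, whereas the chosen plan sets the stereocentre by a ketone reduction and transfers it by an SN2 displacement.
- Where it is the better plan: convergence, and the catalytic setting of C2 in the ring-forming event.
- Step economy: the two plans should be about equal, because the redox correction at C4 and the deprotection add steps after the cycloaddition.

Alternative 2: Ring C is cut at C2–C3.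
- Forward key step: Rh2(PTTL)4, a dimer of divalent rhodium taken from the enantiomeric series that gives (S)-C2, would decompose the diazoketone A5 (2-diazo-1-[2-(4-methoxy-3-prenylbenzyloxy)-4,6-bis(tert-butyldimethylsilyloxy)phenyl]ethanone). The carbenic C3 would insert into one of the two enantiotopic benzylic C2–H bonds, which are activated by the ether oxygen and by ring B. This closes the six-membered ring and gives A6 ((S)-5,7-bis(tert-butyldimethylsilyloxy)-4'-methoxy-3'-prenylflavanone).
- In its favour: C2 is set from an achiral precursor by the catalyst in the C–C bond-forming step, no leaving group ever sits at the ionizable benzylic carbon, and the product is at the right oxidation level.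
- Against it here: attack of the ether oxygen on the carbene followed by a benzyl shift is a well-known competitor with benzyl ethers, and a six-membered C–H insertion is less favoured than a five-membered one. A carbene with a single acceptor group is reactive enough to add to the electron-rich ring B or to the prenyl alkene of a second molecule. A5 needs diazoalkane chemistry. Fluoride desilylation of A6 exposes a 5-hydroxyflavanone to base, with the risk of ring opening and racemization.
- Comparison on structure: ring A is taken preformed and only ring C is built.
- Comparison on mechanism: the catalyst must choose between two enantiotopic hydrogens, a demanding task for this carbene class, whereas the chosen plan relies on ketone reduction and SN2 inversion.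
- Where it is the better plan: avoiding an SN2 inversion at C2.
- Step economy: about equal or slightly better in step count.
- Overall: the chemoselectivity of the carbene is less secure than the chain folding of the chosen plan.

Alternative 3: Ring C is cut at O1–C8a and C4–C4a.
- Forward key step: CsF would release the aryne A8 (3,5-bis(methoxymethoxy)benzyne) from the silyl triflate A7 (3,5-bis(methoxymethoxy)-2-(trimethylsilyl)phenyl trifluoromethanesulfonate). The alkoxide of the hydroxy ester A9 (methyl (S)-3-hydroxy-3-(4-methoxy-3-prenylphenyl)propanoate, the enantiomer of 9, available from 8 with the mirror-image catalyst) would add to the aryne carbon remote from the flanking alkoxy group (C8a). The aryl anion formed next to that alkoxy group (C4a) would then attack the ester, giving A10 ((S)-5,7-bis(methoxymethoxy)-4'-methoxy-3'-prenylflavanone).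
- In its favour: no bond to the stereocentre is touched, so its configuration is simply retained. The regiochemistry follows from the inductive effect of the alkoxy group next to the aryne. The longest linear sequence from 8 is very short.
- Against it here: a hindered secondary alkoxide is a modest aryne nucleophile, and as a β-hydroxy ester it can undergo retro-aldol cleavage or E1cB dehydration under the basic fluoride conditions. Proton transfer to the aryl anion competes with the acyl transfer. The 5-alkoxyflavanone formed can open to the chalcone in the same medium. A7 needs a multistep preparation, and an acidic deprotection closes the route.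
- Comparison on structure: both plans use the same chiral three-carbon piece, but this one attaches a preformed ring A and the chosen plan grows ring A from the chain.
- Comparison on mechanism: the aryne cascade is less predictable than the magnesium-templated Claisen closure.
- Where it is the better plan: retention at C2 in place of an SN2 inversion at a para-methoxybenzylic carbon, and the length of the longest linear sequence.
- Step economy: the total count is about equal once A7 is included.

Key step: step 9

Assumption: the facial sense of RuCl[(R,R)-TsDPEN](p-cymene) on the aroylacetate 8 is taken to follow that on simple aryl alkyl ketones (aryl group against the η6-arene), which gives the (R)-carbinol needed for inversion to (S)-C2 in the last step.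

## Steps

Step 1
Reactants: 1 methyl 4-hydroxybenzoate; 2 prenyl bromide (1-bromo-3-methylbut-2-ene)
Product: 4 methyl 4-hydroxy-3-(3-methylbut-2-en-1-yl)benzoate, via sodium aryloxide 3 (not isolated)
Conditions: NaH (1.05 equiv), toluene, 0 °C to rt; then 2, rt to 60 °C
Reagents that add atoms: none
Why: Ortho-C-alkylation of a phenoxide; in toluene the sodium aryloxide 3 is a tight, unsolvated aggregate whose oxygen is shielded by Na+, so the primary allylic bromide is attacked by the ortho carbon (SN2 at CH2) and the dienone tautomerizes back to the phenol; the para position is blocked by the ester and the two ortho positions are equivalent, so only one C-prenyl isomer can form.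

Step 2
Reactants: 4 methyl 4-hydroxy-3-(3-methylbut-2-en-1-yl)benzoate
Product: 5 methyl 4-methoxy-3-(3-methylbut-2-en-1-yl)benzoate
Conditions: MeI, K2CO3, acetone, reflux
Reagents that add atoms: iodomethane, CI
Why: Williamson ether synthesis; the phenoxide formed by K2CO3 is methylated at oxygen, and the ester and the trisubstituted alkene are inert.

Step 3
Reactants: 5 methyl 4-methoxy-3-(3-methylbut-2-en-1-yl)benzoate; 6 methyl acetate
Product: 8 methyl 3-(4-methoxy-3-prenylphenyl)-3-oxopropanoate, via methyl acetate lithium enolate 7 (not isolated)
Conditions: LiN(SiMe3)2 (2.5 equiv), 6 (2.5 equiv), THF, −78 °C; then 5, −78 to 0 °C; aq NH4Cl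
Reagents that add atoms: none
Why: Crossed Claisen condensation; 5 has no α-hydrogen and can act only as acceptor, the enolate 7 is preformed at low temperature to limit self-condensation, and deprotonation of the β-keto ester by the second equivalent of base drives the addition–elimination forward.

Step 4
Reactants: 8 methyl 3-(4-methoxy-3-prenylphenyl)-3-oxopropanoate
Product: 9 methyl (R)-3-hydroxy-3-(4-methoxy-3-prenylphenyl)propanoate
Conditions: RuCl[(R,R)-TsDPEN](p-cymene) (1 mol %), HCO2H–Et3N (5:2), CH2Cl2, 30 °C
Reagents that add atoms: none
Why: Noyori–Ikariya asymmetric transfer hydrogenation; Ru–H and N–H are transferred to C=O in a six-membered outer-sphere transition state in which the aryl ring of 8 lies against the η6-p-cymene ligand (CH/π contact), so the (R,R)-ligand should deliver hydride to the Si face and set the (R)-carbinol, while the isolated prenyl alkene and the ester are not reduced.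

Step 5
Reactants: 9 methyl (R)-3-hydroxy-3-(4-methoxy-3-prenylphenyl)propanoate
Product: 10 methyl (R)-3-(tert-butyldimethylsilyloxy)-3-(4-methoxy-3-prenylphenyl)propanoate
Conditions: TBSCl, imidazole, DMF, rt
Reagents that add atoms: tert-butyldimethylsilyl chloride, CC(C)(C)[Si](C)(C)Cl
Why: Silylation of a secondary alcohol through an N-silylimidazolium donor; the silyl ether blocks lactol formation and retro-aldol cleavage in steps 6 to 9 and is stable to amide bases and to methoxide, and no bond to the stereocentre is touched.

Step 6
Reactants: 10 methyl (R)-3-(tert-butyldimethylsilyloxy)-3-(4-methoxy-3-prenylphenyl)propanoate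
Product: 11 (R)-3-(tert-butyldimethylsilyloxy)-N-methoxy-3-(4-methoxy-3-prenylphenyl)-N-methylpropanamide
Conditions: MeNH(OMe)·HCl, i-PrMgCl, THF, −20 to 0 °C; aq NH4Cl
Reagents that add atoms: N,O-dimethylhydroxylamine hydrochloride, CNOC.Cl
Why: Direct aminolysis of the ester by the chloromagnesium amide of N,O-dimethylhydroxylamine (Weinreb amide synthesis); the weakly basic nucleophile adds at −20 °C without enolizing the ester, so β-elimination of the silyloxy group is not expected, and the product is a stable, purifiable acyl donor that cannot over-add.

Step 7
Reactants: 12 dehydroacetic acid (3-acetyl-6-methyl-2H-pyran-2,4(3H)-dione)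
Product: 14 methyl 3,5-dioxohexanoate, via methyl 2-acetyl-3,5-dioxohexanoate 13 (not isolated)
Conditions: Mg(OMe)2, MeOH, reflux; then cold 1 M HCl
Reagents that add atoms: magnesium methoxide, [Mg+2].[O-]C.[O-]C (its methoxide, in exchange with the solvent methanol, CO, becomes the ester OMe)
Why: Methoxide opens the enol lactone of 12 to 13, and a retro-Claisen cleavage, steered by magnesium chelation of the 3,5-diketo ester that remains, removes the extra acetyl group as methyl acetate; this is the known degradation of 12 to the 3,5-dioxohexanoate.

Step 8
Reactants: 14 methyl 3,5-dioxohexanoate; 11 (R)-3-(tert-butyldimethylsilyloxy)-N-methoxy-3-(4-methoxy-3-prenylphenyl)-N-methylpropanamide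
Product: 17 methyl (R)-9-(tert-butyldimethylsilyloxy)-9-(4-methoxy-3-prenylphenyl)-3,5,7-trioxononanoate, via trilithium trianion 15 (not isolated), via tetrahedral adduct 16 (not isolated)
Conditions: 14, LiN(iPr)2 (3.1 equiv per 14), THF, −78 to 0 °C; then 11 (0.5 equiv per 14), −78 to −20 °C; AcOH, −78 °C, then pH 5 buffer; used without delay
Reagents that add atoms: none
Why: Acylation of a poly-β-carbonyl polyanion at its terminal carbon; in 15 the last-formed, least stabilized carbanion (the former methyl group) is by far the most nucleophilic site and adds to the amide carbonyl, and the chelated adduct 16 holds the new acyl group at the hemiaminal stage until the acidic quench, so the triketo ester is never exposed to the base.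

Step 9
Reactants: 17 methyl (R)-9-(tert-butyldimethylsilyloxy)-9-(4-methoxy-3-prenylphenyl)-3,5,7-trioxononanoate
Product: 19 (R)-3-(tert-butyldimethylsilyloxy)-3-(4-methoxy-3-prenylphenyl)-1-(2,4,6-trihydroxyphenyl)propan-1-one, via 2-acylcyclohexane-1,3,5-trione 18 (not isolated)
Conditions: Mg(OMe)2 (6 equiv), MeOH, argon, rt; then cold 0.5 M HCl to pH 4
Reagents that add atoms: none
Why: Mg(OMe)2 turns 17 into a magnesium polyenolate in which the most acidic methylenes, C4 and C6 (each flanked by two ketones), are deprotonated and the oxygens at C3, C5 and C7 are held as chelates. C6 then attacks the C1 ester carbonyl, the one carbonyl of the chain that is not part of an enolate, in an intramolecular Claisen (Dieckmann-type) acyl substitution; methoxide leaves and the C6–C1 bond (the later C4a–C5 bond) closes ring A in a 6-exo-trig mode to give the trione 18. Threefold enolization of 18 gives the aromatic acylphloroglucinol 19, which makes the closure irreversible. The closest known reaction type is the biomimetic Claisen cyclization of 3,5,7-triketo esters to acylphloroglucinols, the laboratory counterpart of the ring closure of chalcone biosynthesis. No stereocentre is formed; C9 is not enolizable and no bond to it is touched, so its (R) configuration should be carried through. The selectivity needed is Claisen closure (C6 onto C1) over aldol closure (C2 onto C7) and over O-cyclization: the C7 ketone is masked inside the C5–C7 magnesium diketonate, C2 is the least acidic of the three activated methylenes, the methyl ester is matched to methoxide so that transesterification is degenerate and no carboxylate can form in the water-free medium, and Mg2+ bound at the C3 oxygen activates the ester. β-Elimination of the silyloxy group would need deprotonation at C8, the second α-position of an already enolized diketonate, which is out of reach of methoxide, and the silyl ether keeps the C9 oxygen from adding to C5.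

Step 10
Reactants: 19 (R)-3-(tert-butyldimethylsilyloxy)-3-(4-methoxy-3-prenylphenyl)-1-(2,4,6-trihydroxyphenyl)propan-1-one
Product: 20 (R)-3-hydroxy-3-(4-methoxy-3-prenylphenyl)-1-(2,4,6-trihydroxyphenyl)propan-1-one
Conditions: HF·pyridine, pyridine, THF, 0 °C to rt
Reagents that add atoms: none
Why: Fluoride-driven Si–O cleavage (strong Si–F bond); buffering with excess pyridine keeps the medium too weakly basic for E1cB dehydration of the β-hydroxy ketone and too weakly acidic for ionization of the para-methoxybenzylic C–O bond, so the (R) configuration should be preserved and the phenols and the prenyl group stay untouched.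

Step 11
Reactants: 20 (R)-3-hydroxy-3-(4-methoxy-3-prenylphenyl)-1-(2,4,6-trihydroxyphenyl)propan-1-one
Product: 22 4'-O-methyllicoflavanone ((S)-5,7-dihydroxy-2-(4-methoxy-3-prenylphenyl)chroman-4-one), via alkoxyphosphonium phenoxide 21 (not isolated)
Conditions: PPh3, DIAD, toluene–THF (0.01 M), −20 °C to rt
Reagents that add atoms: none
Why: Mitsunobu cyclodehydration; PPh3 and DIAD activate the benzylic hydroxyl as the alkoxyphosphonium 21 and an ortho-phenoxide displaces Ph3PO intramolecularly (6-exo-tet, SN2) with inversion, turning the (R)-carbinol into (S)-C2; the two ortho hydroxyls are equivalent, the para hydroxyl cannot reach C2, and the neutral, dilute, low-polarity medium disfavours ionization, intermolecular etherification and retro-oxa-Michael opening of the 5-hydroxyflavanone.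

## Compound list

1 | methyl 4-hydroxybenzoate | COC(=O)c1ccc(O)cc1 | starting material
2 | prenyl bromide (1-bromo-3-methylbut-2-ene) | CC(C)=CCBr | starting material
3 | sodium 4-(methoxycarbonyl)phenoxide (formed in the flask) | COC(=O)c1ccc([O-])cc1.[Na+] | intermediate
4 | methyl 4-hydroxy-3-(3-methylbut-2-en-1-yl)benzoate | COC(=O)c1ccc(O)c(CC=C(C)C)c1 | intermediate
5 | methyl 4-methoxy-3-(3-methylbut-2-en-1-yl)benzoate | COc1ccc(C(=O)OC)cc1CC=C(C)C | intermediate
6 | methyl acetate | CC(=O)OC | starting material
7 | lithium enolate of methyl acetate (formed in the flask) | C=C([O-])OC.[Li+] | intermediate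
8 | methyl 3-(4-methoxy-3-prenylphenyl)-3-oxopropanoate | COc1ccc(C(=O)CC(=O)OC)cc1CC=C(C)C | intermediate
9 | methyl (R)-3-hydroxy-3-(4-methoxy-3-prenylphenyl)propanoate | COc1ccc([C@H](O)CC(=O)OC)cc1CC=C(C)C | intermediate
10 | methyl (R)-3-(tert-butyldimethylsilyloxy)-3-(4-methoxy-3-prenylphenyl)propanoate | COc1ccc([C@H](O[Si](C)(C)C(C)(C)C)CC(=O)OC)cc1CC=C(C)C | intermediate
11 | (R)-3-(tert-butyldimethylsilyloxy)-N-methoxy-3-(4-methoxy-3-prenylphenyl)-N-methylpropanamide | COc1ccc([C@H](O[Si](C)(C)C(C)(C)C)CC(=O)N(C)OC)cc1CC=C(C)C | intermediate
12 | dehydroacetic acid | CC(=O)C1C(=O)C=C(C)OC1=O | starting material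
13 | methyl 2-acetyl-3,5-dioxohexanoate (formed in the flask) | COC(=O)C(C(C)=O)C(=O)CC(C)=O | intermediate
14 | methyl 3,5-dioxohexanoate | COC(=O)CC(=O)CC(C)=O | intermediate
15 | trilithium trianion of methyl 3,5-dioxohexanoate (formed in the flask) | [Li+].[Li+].[Li+].C=C([O-])C=C([O-])C=C([O-])OC | intermediate
16 | trilithium tetrahedral adduct of 15 and 11 (formed in the flask) | COc1ccc([C@H](O[Si](C)(C)C(C)(C)C)CC([O-])(CC([O-])=CC([O-])=CC(=O)OC)N(C)OC)cc1CC=C(C)C.[Li+].[Li+].[Li+] | intermediate
17 | methyl (R)-9-(tert-butyldimethylsilyloxy)-9-(4-methoxy-3-prenylphenyl)-3,5,7-trioxononanoate | COc1ccc([C@H](O[Si](C)(C)C(C)(C)C)CC(=O)CC(=O)CC(=O)CC(=O)OC)cc1CC=C(C)C | intermediate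
18 | 2-[(R)-3-(tert-butyldimethylsilyloxy)-3-(4-methoxy-3-prenylphenyl)propanoyl]cyclohexane-1,3,5-trione (formed in the flask) | COc1ccc([C@H](O[Si](C)(C)C(C)(C)C)CC(=O)C2C(=O)CC(=O)CC2=O)cc1CC=C(C)C | intermediate
19 | (R)-3-(tert-butyldimethylsilyloxy)-3-(4-methoxy-3-prenylphenyl)-1-(2,4,6-trihydroxyphenyl)propan-1-one | COc1ccc([C@H](O[Si](C)(C)C(C)(C)C)CC(=O)c2c(O)cc(O)cc2O)cc1CC=C(C)C | intermediate
20 | (R)-3-hydroxy-3-(4-methoxy-3-prenylphenyl)-1-(2,4,6-trihydroxyphenyl)propan-1-one | COc1ccc([C@H](O)CC(=O)c2c(O)cc(O)cc2O)cc1CC=C(C)C | intermediate
21 | (R)-alkoxytriphenylphosphonium ortho-phenoxide zwitterion of 20 (formed in the flask) | COc1ccc([C@H](O[P+](c2ccccc2)(c2ccccc2)c2ccccc2)CC(=O)c2c(O)cc(O)cc2[O-])cc1CC=C(C)C | intermediate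
22 | 4'-O-methyllicoflavanone, (S)-5,7-dihydroxy-2-(4-methoxy-3-prenylphenyl)chroman-4-one | COc1ccc([C@@H]2CC(=O)c3c(O)cc(O)cc3O2)cc1CC=C(C)C | target

## Step count and least certain steps

Total: 11 steps. Longest linear sequence: 10 steps (steps 1 to 6 and 8 to 11, from 1); step 7 is a one-step branch from 12. The stereocentre is set in step 4 as (R), carried unchanged through steps 5 to 10 and inverted to (S) in step 11.

Step 9 (key step). Most likely to go wrong: closure in the wrong sense, that is aldol-type attack of C2 on the C7 ketone followed by dehydration, or O-cyclization during the acidic work-up. The chain offers two nucleophilic methylenes and four carbonyls, and the choice rests on magnesium chelation and not on a structural block. Slow loss of silanolate from C9 on long exposure to base is a secondary risk. Fallback, setting out from 11 and coming back at 19: ring A is attached preformed instead of being built.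
- Phloroglucinol is converted with MOMCl and NaH in DMF into 1,3,5-tris(methoxymethoxy)benzene F1.
- F1 is lithiated between two acetal oxygens (n-BuLi, THF, 0 °C) to 2,4,6-tris(methoxymethoxy)phenyllithium F2.
- F2 is added to 11 at −78 °C to give (R)-3-(tert-butyldimethylsilyloxy)-3-(4-methoxy-3-prenylphenyl)-1-[2,4,6-tris(methoxymethoxy)phenyl]propan-1-one F3.
- The three aryl acetals are removed under non-protic conditions (TMSOTf, 2,2'-bipyridyl, MeCN, 0 °C; then water), which should spare the benzylic silyl ether and return 19.

Step 8. Most likely to go wrong: proton transfer in place of C–C bond formation. The terminal carbanion of 15 is basic enough to enolize 11, after which silanolate is lost by E1cB, and 15 is a poorly soluble aggregate. Premature cyclization of 17 during work-up is the second risk. Fallback, setting out from 11 and coming back at 19 (it makes step 7 unnecessary): the polyketide half is used as a lactone-masked dianion.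
- Commercial 4-hydroxy-6-methyl-2H-pyran-2-one is converted with LiN(iPr)2 (2.2 equiv, THF, −78 °C) into its dilithium dianion F4.
- F4 is acylated at the 6-methyl carbon by 11 to give 6-[(4R)-4-(tert-butyldimethylsilyloxy)-4-(4-methoxy-3-prenylphenyl)-2-oxobutyl]-4-hydroxy-2H-pyran-2-one F5, a stable, isolable lactone form of the acid of 17.
- Mg(OMe)2 in methanol should open the lactone of F5 to 17 in the flask and carry it through the Claisen closure to 19.

Step 11. Most likely to go wrong: erosion of configuration and loss of material through slow ring closure. The para hydroxyl is the most acidic site, so the ortho-phenoxide that must attack is present only in low concentration. The activated para-methoxybenzylic carbinol then has time to ionize, to eliminate to the chalcone (which recloses without selectivity), or to be etherified by a second molecule. Fallback, setting out from 19 and coming back at 22: the competing phenols are masked so that the only acidic site is the nucleophile.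
- MOMCl (2.2 equiv) and i-Pr2NEt in CH2Cl2 at 0 °C etherify the para hydroxyl and one ortho hydroxyl and leave the ketone-chelated one, giving (R)-3-(tert-butyldimethylsilyloxy)-1-[2-hydroxy-4,6-bis(methoxymethoxy)phenyl]-3-(4-methoxy-3-prenylphenyl)propan-1-one F6.
- HF·pyridine with pyridine gives (R)-3-hydroxy-1-[2-hydroxy-4,6-bis(methoxymethoxy)phenyl]-3-(4-methoxy-3-prenylphenyl)propan-1-one F7.
- PPh3 and DIAD close F7 with inversion to (S)-5,7-bis(methoxymethoxy)-4'-methoxy-3'-prenylflavanone F8, which has the structure of A10.
- HCl in methanol at rt to 40 °C removes the two acetals and gives 22.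

Step 1. Most likely to go wrong: alkylation at oxygen in place of carbon, and a second alkylation of the product, because the ester-stabilized phenoxide is a weak carbon nucleophile. Fallback, setting out from 1 and coming back at 4: the prenyl group is delivered by a sigmatropic shift.
- 1 is O-alkylated with 3-chloro-3-methylbut-1-yne (DBU, CuCl2 cat., MeCN, 0 °C) to methyl 4-[(2-methylbut-3-yn-2-yl)oxy]benzoate F9.
- Semi-hydrogenation (H2, Pd/CaCO3 poisoned with Pb(OAc)2, quinoline, EtOAc) gives methyl 4-[(2-methylbut-3-en-2-yl)oxy]benzoate F10.
- Aromatic Claisen rearrangement of F10 (xylene, 130 °C) moves the allyl unit to the ortho carbon with allylic transposition and gives 4.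

## Further compounds

F1 | step 9 | 1,3,5-tris(methoxymethoxy)benzene | COCOc1cc(OCOC)cc(OCOC)c1
F2 | step 9 | 2,4,6-tris(methoxymethoxy)phenyllithium | [Li]c1c(OCOC)cc(OCOC)cc1OCOC
F3 | step 9 | (R)-3-(tert-butyldimethylsilyloxy)-3-(4-methoxy-3-prenylphenyl)-1-[2,4,6-tris(methoxymethoxy)phenyl]propan-1-one | COc1ccc([C@H](O[Si](C)(C)C(C)(C)C)CC(=O)c2c(OCOC)cc(OCOC)cc2OCOC)cc1CC=C(C)C
F4 | step 8 | dilithium dianion of 4-hydroxy-6-methyl-2H-pyran-2-one | [Li+].[Li+].[CH2-]c1cc([O-])cc(=O)o1
F5 | step 8 | 6-[(4R)-4-(tert-butyldimethylsilyloxy)-4-(4-methoxy-3-prenylphenyl)-2-oxobutyl]-4-hydroxy-2H-pyran-2-one | COc1ccc([C@H](O[Si](C)(C)C(C)(C)C)CC(=O)Cc2cc(O)cc(=O)o2)cc1CC=C(C)C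
F6 | step 11 | (R)-3-(tert-butyldimethylsilyloxy)-1-[2-hydroxy-4,6-bis(methoxymethoxy)phenyl]-3-(4-methoxy-3-prenylphenyl)propan-1-one | COc1ccc([C@H](O[Si](C)(C)C(C)(C)C)CC(=O)c2c(O)cc(OCOC)cc2OCOC)cc1CC=C(C)C
F7 | step 11 | (R)-3-hydroxy-1-[2-hydroxy-4,6-bis(methoxymethoxy)phenyl]-3-(4-methoxy-3-prenylphenyl)propan-1-one | COc1ccc([C@H](O)CC(=O)c2c(O)cc(OCOC)cc2OCOC)cc1CC=C(C)C
F8 | step 11 | (S)-5,7-bis(methoxymethoxy)-4'-methoxy-3'-prenylflavanone | COc1ccc([C@@H]2CC(=O)c3c(OCOC)cc(OCOC)cc3O2)cc1CC=C(C)C
F9 | step 1 | methyl 4-[(2-methylbut-3-yn-2-yl)oxy]benzoate | COC(=O)c1ccc(OC(C)(C)C#C)cc1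
F10 | step 1 | methyl 4-[(2-methylbut-3-en-2-yl)oxy]benzoate | COC(=O)c1ccc(OC(C)(C)C=C)cc1
A1 | alternative 1 | 2-(dimethoxymethyl)-3,5-bis(methoxymethoxy)phenol | COC(OC)c1c(O)cc(OCOC)cc1OCOC
A2 | alternative 1 | 4-methoxy-3-prenylstyrene | COc1ccc(C=C)cc1CC=C(C)C
A3 | alternative 1 | 6-(methoxymethylidene)-3,5-bis(methoxymethoxy)cyclohexa-2,4-dien-1-one | COC=C1C(=O)C=C(OCOC)C=C1OCOC
A4 | alternative 1 | (2S,4S)-4-methoxy-5,7-bis(methoxymethoxy)-2-(4-methoxy-3-prenylphenyl)chroman | COc1ccc([C@@H]2C[C@H](OC)c3c(OCOC)cc(OCOC)cc3O2)cc1CC=C(C)C
A5 | alternative 2 | 2-diazo-1-[2-(4-methoxy-3-prenylbenzyloxy)-4,6-bis(tert-butyldimethylsilyloxy)phenyl]ethanone | COc1ccc(COc2cc(O[Si](C)(C)C(C)(C)C)cc(O[Si](C)(C)C(C)(C)C)c2C(=O)C=[N+]=[N-])cc1CC=C(C)C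
A6 | alternative 2 | (S)-5,7-bis(tert-butyldimethylsilyloxy)-4'-methoxy-3'-prenylflavanone | COc1ccc([C@@H]2CC(=O)c3c(O[Si](C)(C)C(C)(C)C)cc(O[Si](C)(C)C(C)(C)C)cc3O2)cc1CC=C(C)C
A7 | alternative 3 | 3,5-bis(methoxymethoxy)-2-(trimethylsilyl)phenyl trifluoromethanesulfonate | COCOc1cc(OCOC)c([Si](C)(C)C)c(OS(=O)(=O)C(F)(F)F)c1
A8 | alternative 3 | 3,5-bis(methoxymethoxy)benzyne | C1#CC(OCOC)=CC(OCOC)=C1
A9 | alternative 3 | methyl (S)-3-hydroxy-3-(4-methoxy-3-prenylphenyl)propanoate | COc1ccc([C@@H](O)CC(=O)OC)cc1CC=C(C)C
A10 | alternative 3 | (S)-5,7-bis(methoxymethoxy)-4'-methoxy-3'-prenylflavanone | COc1ccc([C@@H]2CC(=O)c3c(OCOC)cc(OCOC)cc3O2)cc1CC=C(C)C
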